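Numbering: ring A = C1 (CMe2), C2 (CHBr), C3, C4, C5 (C(Me)–O6), C11 (CH); ring B = C5, O6, C7 (=C12HBr), C8 (Me) and C9 (oxirane carbons), C10, C11.
Cuts: first O6–C7 and C12–Br (ring B, alkynol bromo-etherification). Next C7–C12, the oxirane oxygen and C8=C9 (arm growth from a C9 aldehyde). Then C5–CH3, C5–O6 and C2–Br, and last C3–C4 of ring A.
Enabling feature: C11–H lies between quaternary C1 and C5H2, carries the two-carbon arm C10–C9, and C1 is followed by C2–C3. This is (R)-α-campholenic aldehyde with its vinylic methyl read as C3 and its ring CH2 as C5. Cleaving its ring alkene (C2=C4) and closing C3–C4 by aldol condensation enlarges the cyclopentene to ring A.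
Forward order: ring A (step 3), oxygen at C5, bromine at C2, tertiary carbinol at C5, arm extension by C8, C7 and C12, ring B last (step 21).
Stereochemistry: C11 comes from the terpene; C2 from axial hydrogen-atom delivery to an α-bromo radical; C5 from peracid attack anti to the axial C1 methyl and to C10; C8/C9 from tartrate-controlled epoxidation of a (Z)-allylic alcohol; (E)-C7=C12 from anti addition of O6 and Br.

Key step: step 3

Assumption: commercial (R)-α-campholenic aldehyde of high enantiomeric purity is used, because C11 relays every substrate-controlled centre. The transient C5 carbinol centre made in step 5 is drawn as the epimer expected from attack anti to the arm and is erased in step 10.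

Step 1
Reactants: 1 (R)-α-campholenic aldehyde, 2-[(1R)-2,2,3-trimethylcyclopent-3-en-1-yl]acetaldehyde; 2 trimethyl orthoformate
Product: 3 (4R)-4-(2,2-dimethoxyethyl)-1,5,5-trimethylcyclopent-1-ene
Conditions: HC(OMe)3, p-TsOH·H2O (cat.), MeOH, rt
Reagents that add atoms: trimethyl orthoformate (2), COC(OC)OC
Why: Acid-catalysed acetalisation with an orthoester as water scavenger masks the C9 aldehyde, so that only the two carbonyl groups created in step 2 can take part in the aldol step, and C11 is not touched.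

Step 2
Reactants: 3 (4R)-4-(2,2-dimethoxyethyl)-1,5,5-trimethylcyclopent-1-ene
Product: 5 (3R)-3-(2,2-dimethoxyethyl)-4,4-dimethyl-5-oxohexanal, via secondary ozonide 4 (not isolated)
Conditions: O3, CH2Cl2, −78 °C, stopped at the end point; then Me2S, −78 °C → rt
Reagents that add atoms: ozone, [O-][O+]=O
Why: Ozonolysis (Criegee mechanism) cleaves the only C=C bond, the electron-rich trisubstituted ring alkene, and reductive work-up of the ozonide stops at the C2 methyl ketone and the C4 aldehyde, while a prompt stop spares the acetal C–H.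

Step 3
Reactants: 5 (3R)-3-(2,2-dimethoxyethyl)-4,4-dimethyl-5-oxohexanal
Product: 7 (5R)-5-(2,2-dimethoxyethyl)-6,6-dimethylcyclohex-2-en-1-one, via aldol 6 (not isolated)
Conditions: KOH, MeOH (dilute), 0 °C → rt
Reagents that add atoms: none
Why: Hydroxide deprotonates 5 reversibly; the ketone can enolise only at its methyl group C3 because C1 is quaternary, this enolate adds to the C4 aldehyde to give aldol 6, and 6 loses water by E1cB to the conjugated C2 enone. The closest known reaction type is the intramolecular aldol condensation of the 1,5-keto aldehydes obtained by oxidative cleavage of 1-methylcyclopentenes, a standard five-to-six ring enlargement. Ring A closes in the 6-(enolendo)-exo-trig mode with formation of C3–C4. The only new stereocentre, the C4 carbinol of 6, is erased on dehydration, so no stereocontrol is needed. The step needs the ketone enolate to pair with the aldehyde acceptor: the aldehyde enolate at C5 could reach the ketone only through a four-membered ring and reverts by retro-aldol, and dilution holds back intermolecular aldol reactions. C11 is β to both carbonyl groups of 5 and never α to one, so the terpene configuration is kept, and the acetal is inert to base.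

Step 4
Reactants: 7 (5R)-5-(2,2-dimethoxyethyl)-6,6-dimethylcyclohex-2-en-1-one
Product: 8 tert-butyl{[(5S)-5-(2,2-dimethoxyethyl)-6,6-dimethylcyclohexa-1,3-dien-1-yl]oxy}dimethylsilane
Conditions: KN(SiMe3)2, TBSCl, THF, −78 → 0 °C
Reagents that add atoms: tert-butyldimethylsilyl chloride, CC(C)(C)[Si](C)(C)Cl
Why: With C1 quaternary the enone can be deprotonated only at the γ-position C5, and O-silylation of the extended dienolate (silyl dienol ether formation) gives the 1-silyloxy-1,3-diene under acid-free conditions that keep the acetal.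

Step 5
Reactants: 8 tert-butyl{[(5S)-5-(2,2-dimethoxyethyl)-6,6-dimethylcyclohexa-1,3-dien-1-yl]oxy}dimethylsilane
Product: 9 (4R,5R)-5-(2,2-dimethoxyethyl)-4-hydroxy-6,6-dimethylcyclohex-2-en-1-one
Conditions: mCPBA, NaHCO3, CH2Cl2, −20 °C; aqueous work-up
Reagents that add atoms: 3-chloroperbenzoic acid, O=C(OO)c1cccc(Cl)c1
Why: Vinylogous Rubottom oxidation: the peracid epoxidises the distal C4=C5 bond of the silyl dienol ether on the face anti to the C11 arm, and push from the silyloxy group opens the epoxide to the γ-hydroxy enone with loss of silicon, which puts oxygen on C5 while C11 is still not α to a carbonyl group.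

Step 6
Reactants: 9 (4R,5R)-5-(2,2-dimethoxyethyl)-4-hydroxy-6,6-dimethylcyclohex-2-en-1-one
Product: 10 (3R,4R)-3-(2,2-dimethoxyethyl)-4-hydroxy-2,2-dimethylcyclohexan-1-one
Conditions: H2 (1 atm), Pd/C, EtOAc, rt
Reagents that add atoms: none
Why: Heterogeneous catalytic hydrogenation saturates the conjugated C3=C4 bond under neutral conditions that leave ketone, carbinol and acetal alone.

Step 7
Reactants: 10 (3R,4R)-3-(2,2-dimethoxyethyl)-4-hydroxy-2,2-dimethylcyclohexan-1-one
Product: 11 (E)-hydrazone of 10, NH2 turned away from C1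
Conditions: N2H4·H2O (excess), Et3N, EtOH, reflux
Reagents that add atoms: hydrazine, NN
Why: Hydrazone formation works for α-quaternary ketones on heating, the basic medium protects the acetal, and excess hydrazine holds back azine formation.

Step 8
Reactants: 11 (E)-hydrazone of 10
Product: 12 (1R,6R)-4-bromo-6-(2,2-dimethoxyethyl)-5,5-dimethylcyclohex-3-en-1-ol
Conditions: NBS (2.2 equiv), pyridine, −10 °C
Reagents that add atoms: N-bromosuccinimide, O=C1CCC(=O)N1Br
Why: Barton vinyl halide synthesis: NBS oxidises the hydrazone to the diazoalkane and brominates it, and loss of N2 and of the only adjacent proton (C3–H) gives the C2=C3 alkenyl bromide, a sequence known for α-quaternary ketone hydrazones that carry free secondary hydroxyl groups.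

Step 9
Reactants: 12 (1R,6R)-4-bromo-6-(2,2-dimethoxyethyl)-5,5-dimethylcyclohex-3-en-1-ol
Product: 13 (1R,2R,4R)-4-bromo-2-(2,2-dimethoxyethyl)-3,3-dimethylcyclohexan-1-ol
Conditions: Mn(dpm)3 (cat., dpm = dipivaloylmethanate), PhSiH3, t-BuOOH, i-PrOH, rt
Reagents that add atoms: none
Why: Radical hydrogenation by hydrogen-atom transfer, known to turn alkenyl halides into alkyl halides without loss of halogen: the manganese hydride adds H to C3, and the α-bromo radical at C2 takes its second H on the axial face opposite the axial C1 methyl, which sets C2 with equatorial bromine cis to the equatorial C11 arm.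

Step 10
Reactants: 13 (1R,2R,4R)-4-bromo-2-(2,2-dimethoxyethyl)-3,3-dimethylcyclohexan-1-ol
Product: 14 (2R,4R)-4-bromo-2-(2,2-dimethoxyethyl)-3,3-dimethylcyclohexan-1-one
Conditions: Dess–Martin periodinane, NaHCO3, CH2Cl2, rt
Reagents that add atoms: none
Why: Dess–Martin oxidation is neutral and non-enolising; C11 becomes α to a ketone only now that C2 is fixed, so its epimer would have to place the arm or the bromine axial and the required diequatorial isomer is also the thermodynamic one.

Step 11
Reactants: 14 (2R,4R)-4-bromo-2-(2,2-dimethoxyethyl)-3,3-dimethylcyclohexan-1-one; 15 methyltriphenylphosphonium bromide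
Product: 16 (1R,3S)-1-bromo-3-(2,2-dimethoxyethyl)-2,2-dimethyl-4-methylidenecyclohexane
Conditions: Ph3PCH3Br (1.3 equiv), KOt-Bu (1.2 equiv), THF, 0 °C → rt
Reagents that add atoms: methyltriphenylphosphonium bromide (15), C[P+](c1ccccc1)(c1ccccc1)c1ccccc1.[Br-]
Why: Wittig methylenation of the only carbonyl group, with the ylide made from a slight deficit of base so that enolisation of the γ-bromo ketone stays marginal.

Step 12
Reactants: 16 (1R,3S)-1-bromo-3-(2,2-dimethoxyethyl)-2,2-dimethyl-4-methylidenecyclohexane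
Product: 17 (3R,4R,6R)-6-bromo-4-(2,2-dimethoxyethyl)-5,5-dimethyl-1-oxaspiro[2.5]octane
Conditions: mCPBA, NaHCO3, CH2Cl2, 0 °C
Reagents that add atoms: 3-chloroperbenzoic acid, O=C(OO)c1cccc(Cl)c1
Why: Prilezhaev epoxidation: in the chair locked by equatorial bromine and arm, the axial C1 methyl blocks the axial face of C5, so the peracid attacks from the equatorial face anti to C10 (as with the exocyclic alkenes of drimanes and labdanes) and sets C5 with equatorial oxygen.

Step 13
Reactants: 17 (3R,4R,6R)-6-bromo-4-(2,2-dimethoxyethyl)-5,5-dimethyl-1-oxaspiro[2.5]octane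
Product: 18 (1R,2R,4R)-4-bromo-2-(2,2-dimethoxyethyl)-1,3,3-trimethylcyclohexan-1-ol
Conditions: LiEt3BH, THF, −78 → 0 °C; aqueous work-up
Reagents that add atoms: none
Why: SN2 hydride opening of the epoxide at its unsubstituted carbon turns the axial CH2 into the C5 methyl without touching the C5–O bond, while the equatorial, neopentyl C2 bromide offers no backside trajectory at this temperature.

Step 14
Reactants: 18 (1R,2R,4R)-4-bromo-2-(2,2-dimethoxyethyl)-1,3,3-trimethylcyclohexan-1-ol
Product: 21 2-[(1R,3R,6R)-3-bromo-2,2,6-trimethyl-6-(triethylsilyloxy)cyclohexyl]acetaldehyde, via silyl ether acetal 19 (not isolated), via lutidinium salt 20 (not isolated)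
Conditions: TESOTf (1.2 equiv), 2,6-lutidine, CH2Cl2, −78 °C; then TESOTf (2 equiv), 0 °C; then H2O
Reagents that add atoms: triethylsilyl triflate, CC[Si](CC)(CC)OS(=O)(=O)C(F)(F)F; water, O
Why: Silyl triflate and lutidine first silylate the tertiary alcohol, and further TESOTf converts the aldehyde-derived acetal into a lutidinium salt that water hydrolyses under weakly basic conditions (a known chemoselective acetal cleavage), so the aldehyde is freed without acid and cannot be caught by O6 as a lactol.

Step 15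
Reactants: 21 2-[(1R,3R,6R)-3-bromo-2,2,6-trimethyl-6-(triethylsilyloxy)cyclohexyl]acetaldehyde; 22 ethyl 2-[bis(2,2,2-trifluoroethoxy)phosphoryl]propanoate
Product: 23 ethyl (2Z)-4-[(1R,3R,6R)-3-bromo-2,2,6-trimethyl-6-(triethylsilyloxy)cyclohexyl]-2-methylbut-2-enoate
Conditions: 22, KN(SiMe3)2, 18-crown-6, THF, −78 °C
Reagents that add atoms: ethyl 2-[bis(2,2,2-trifluoroethoxy)phosphoryl]propanoate (22), CCOC(=O)C(C)P(=O)(OCC(F)(F)F)OCC(F)(F)F
Why: Still–Gennari olefination: fast, irreversible elimination from the kinetic adduct of the trifluoroethyl phosphonate gives the (Z)-trisubstituted enoate, which places C7 cis to C10 as ring B requires, and the silyl ether rules out oxa-Michael addition of O6.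

Step 16
Reactants: 23 ethyl (2Z)-4-[(1R,3R,6R)-3-bromo-2,2,6-trimethyl-6-(triethylsilyloxy)cyclohexyl]-2-methylbut-2-enoate
Product: 24 (2Z)-4-[(1R,3R,6R)-3-bromo-2,2,6-trimethyl-6-(triethylsilyloxy)cyclohexyl]-2-methylbut-2-en-1-ol
Conditions: i-Bu2AlH (2.5 equiv), CH2Cl2, −78 °C
Reagents that add atoms: none
Why: 1,2-Reduction of the enoate with i-Bu2AlH at low temperature gives the allylic alcohol without touching the alkyl bromide, the silyl ether or the alkene geometry.

Step 17
Reactants: 24 (2Z)-4-[(1R,3R,6R)-3-bromo-2,2,6-trimethyl-6-(triethylsilyloxy)cyclohexyl]-2-methylbut-2-en-1-ol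
Product: 25 [(2R,3S)-3-{[(1R,3R,6R)-3-bromo-2,2,6-trimethyl-6-(triethylsilyloxy)cyclohexyl]methyl}-2-methyloxiran-2-yl]methanol
Conditions: Ti(Oi-Pr)4, D-(−)-diethyl tartrate, t-BuOOH, 4 Å MS, CH2Cl2, −20 °C
Reagents that add atoms: tert-butyl hydroperoxide, CC(C)(C)OO
Why: Sharpless asymmetric epoxidation: reagent control by D-(−)-tartrate gives the (2R,3S)-epoxy alcohol from a (Z)-allylic alcohol, which is C8 and C9 as in the target, and the Z geometry fixes C7 and C10 cis on the oxirane.

Step 18
Reactants: 25 [(2R,3S)-3-{[(1R,3R,6R)-3-bromo-2,2,6-trimethyl-6-(triethylsilyloxy)cyclohexyl]methyl}-2-methyloxiran-2-yl]methanol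
Product: 26 (2S,3S)-3-{[(1R,3R,6R)-3-bromo-2,2,6-trimethyl-6-(triethylsilyloxy)cyclohexyl]methyl}-2-methyloxirane-2-carbaldehyde
Conditions: Dess–Martin periodinane, NaHCO3, CH2Cl2, 0 °C → rt
Reagents that add atoms: none
Why: Buffered Dess–Martin oxidation of the primary epoxy alcohol stops at the aldehyde and spares oxirane and silyl ether; only the descriptor at C8 changes, not its geometry.

Step 19
Reactants: 26 (2S,3S)-3-{[(1R,3R,6R)-3-bromo-2,2,6-trimethyl-6-(triethylsilyloxy)cyclohexyl]methyl}-2-methyloxirane-2-carbaldehyde; 27 dimethyl (1-diazo-2-oxopropyl)phosphonate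
Product: 28 {[(1R,2R,4R)-4-bromo-2-{[(2S,3R)-3-ethynyl-3-methyloxiran-2-yl]methyl}-1,3,3-trimethylcyclohexyl]oxy}triethylsilane
Conditions: 27, K2CO3, MeOH, 0 °C → rt
Reagents that add atoms: dimethyl (1-diazo-2-oxopropyl)phosphonate (27), COP(=O)(OC)C(=[N+]=[N-])C(C)=O
Why: Ohira–Bestmann variant of the Seyferth–Gilbert homologation adds C12 and gives the terminal alkyne under mild carbonate conditions, and the aldehyde cannot epimerise because C8 is quaternary.

Step 20
Reactants: 28 {[(1R,2R,4R)-4-bromo-2-{[(2S,3R)-3-ethynyl-3-methyloxiran-2-yl]methyl}-1,3,3-trimethylcyclohexyl]oxy}triethylsilane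
Product: 29 (1R,2R,4R)-4-bromo-2-{[(2S,3R)-3-ethynyl-3-methyloxiran-2-yl]methyl}-1,3,3-trimethylcyclohexan-1-ol
Conditions: Bu4NF, AcOH (1:1), THF, 0 °C → rt
Reagents that add atoms: none
Why: Fluoride-induced desilylation frees O6, and the acetic acid buffer keeps the tertiary alkoxide from building up and opening the oxirane at C9.

Step 21
Reactants: 29 (1R,2R,4R)-4-bromo-2-{[(2S,3R)-3-ethynyl-3-methyloxiran-2-yl]methyl}-1,3,3-trimethylcyclohexan-1-ol
Product: 30 target CNP0375295.2, trans-fused ring A/oxepane ring B with (E)-C7=C12HBr and the C8–C9 oxirane; in the numbering used here 2R,5R,8S,9S,11R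
Conditions: NBS (1.1 equiv), 4 Å MS, MeCN, 0 °C → rt, dark
Reagents that add atoms: N-bromosuccinimide, O=C1CCC(=O)N1Br
Why: Proposed new method: NBS polarises the terminal alkyne towards a bromirenium-type complex with bromine on the unhindered C12, the C5 hydroxyl attacks C7 from the opposite side in a 7-exo-dig closure and the succinimide anion takes the proton, so anti addition places O6 and Br trans, that is the (E)-bromomethylene enol ether, under self-buffered, acid-free conditions that leave the oxirane and the product enol ether intact; the closure is helped by the trans-diequatorial O6/C10 pair on ring A and by the cis-oxirane, which leave only the C11–C10 and C10–C9 bonds free to rotate, and the closest known reaction type is the 5- and 6-exo-dig halo-etherification and bromo-enol-lactonisation of terminal alkynols and alkynoic acids with N-halosuccinimides, which also gives (E)-halomethylene heterocycles by anti addition but has not been shown for a seven-membered ring, a tertiary alcohol or an oxiranyl alkyne.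

Compound list
1 | (R)-α-campholenic aldehyde | CC1=CC[C@H](CC=O)C1(C)C | starting material
2 | trimethyl orthoformate | COC(OC)OC | starting material
3 | (4R)-4-(2,2-dimethoxyethyl)-1,5,5-trimethylcyclopent-1-ene | CC1=CC[C@H](CC(OC)OC)C1(C)C | intermediate
4 | 3-(2,2-dimethoxyethyl)-1,2,2-trimethyl-6,7,8-trioxabicyclo[3.2.1]octane (secondary ozonide, C11 as in 3, bridgehead isomers) | CC12OOC(O1)C[C@H](CC(OC)OC)C2(C)C | intermediate
5 | (3R)-3-(2,2-dimethoxyethyl)-4,4-dimethyl-5-oxohexanal | CC(=O)C(C)(C)[C@@H](CC(OC)OC)CC=O | intermediate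
6 | (3R)-3-(2,2-dimethoxyethyl)-5-hydroxy-2,2-dimethylcyclohexan-1-one (aldol, C4 epimers) | O=C1CC(O)C[C@H](CC(OC)OC)C1(C)C | intermediate
7 | (5R)-5-(2,2-dimethoxyethyl)-6,6-dimethylcyclohex-2-en-1-one | O=C1C=CC[C@H](CC(OC)OC)C1(C)C | intermediate
8 | tert-butyl{[(5S)-5-(2,2-dimethoxyethyl)-6,6-dimethylcyclohexa-1,3-dien-1-yl]oxy}dimethylsilane | CC(C)(C)[Si](C)(C)OC1=CC=C[C@H](CC(OC)OC)C1(C)C | intermediate
9 | (4R,5R)-5-(2,2-dimethoxyethyl)-4-hydroxy-6,6-dimethylcyclohex-2-en-1-one | O=C1C=C[C@@H](O)[C@H](CC(OC)OC)C1(C)C | intermediate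
10 | (3R,4R)-3-(2,2-dimethoxyethyl)-4-hydroxy-2,2-dimethylcyclohexan-1-one | O=C1CC[C@@H](O)[C@H](CC(OC)OC)C1(C)C | intermediate
11 | (E)-hydrazone of 10 | N/N=C1\CC[C@@H](O)[C@H](CC(OC)OC)C1(C)C | intermediate
12 | (1R,6R)-4-bromo-6-(2,2-dimethoxyethyl)-5,5-dimethylcyclohex-3-en-1-ol | BrC1=CC[C@@H](O)[C@H](CC(OC)OC)C1(C)C | intermediate
13 | (1R,2R,4R)-4-bromo-2-(2,2-dimethoxyethyl)-3,3-dimethylcyclohexan-1-ol | CC1(C)[C@H](Br)CC[C@@H](O)[C@@H]1CC(OC)OC | intermediate
14 | (2R,4R)-4-bromo-2-(2,2-dimethoxyethyl)-3,3-dimethylcyclohexan-1-one | CC1(C)[C@H](Br)CCC(=O)[C@@H]1CC(OC)OC | intermediate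
15 | methyltriphenylphosphonium bromide | C[P+](c1ccccc1)(c1ccccc1)c1ccccc1.[Br-] | starting material
16 | (1R,3S)-1-bromo-3-(2,2-dimethoxyethyl)-2,2-dimethyl-4-methylidenecyclohexane | CC1(C)[C@H](Br)CCC(=C)[C@@H]1CC(OC)OC | intermediate
17 | (3R,4R,6R)-6-bromo-4-(2,2-dimethoxyethyl)-5,5-dimethyl-1-oxaspiro[2.5]octane | CC1(C)[C@H](Br)CC[C@]2(CO2)[C@@H]1CC(OC)OC | intermediate
18 | (1R,2R,4R)-4-bromo-2-(2,2-dimethoxyethyl)-1,3,3-trimethylcyclohexan-1-ol | CC1(C)[C@H](Br)CC[C@@](C)(O)[C@@H]1CC(OC)OC | intermediate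
19 | {[(1R,2R,4R)-4-bromo-2-(2,2-dimethoxyethyl)-1,3,3-trimethylcyclohexyl]oxy}triethylsilane | CC1(C)[C@H](Br)CC[C@@](C)(O[Si](CC)(CC)CC)[C@@H]1CC(OC)OC | intermediate
20 | 1-{2-[(1R,3R,6R)-3-bromo-2,2,6-trimethyl-6-(triethylsilyloxy)cyclohexyl]-1-methoxyethyl}-2,6-dimethylpyridinium triflate (epimers at the N,O-acetal carbon) | CC1(C)[C@H](Br)CC[C@@](C)(O[Si](CC)(CC)CC)[C@@H]1CC(OC)[n+]1c(C)cccc1C.[O-]S(=O)(=O)C(F)(F)F | intermediate
21 | 2-[(1R,3R,6R)-3-bromo-2,2,6-trimethyl-6-(triethylsilyloxy)cyclohexyl]acetaldehyde | CC1(C)[C@H](Br)CC[C@@](C)(O[Si](CC)(CC)CC)[C@@H]1CC=O | intermediate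
22 | ethyl 2-[bis(2,2,2-trifluoroethoxy)phosphoryl]propanoate | CCOC(=O)C(C)P(=O)(OCC(F)(F)F)OCC(F)(F)F | starting material
23 | ethyl (2Z)-4-[(1R,3R,6R)-3-bromo-2,2,6-trimethyl-6-(triethylsilyloxy)cyclohexyl]-2-methylbut-2-enoate | CC1(C)[C@H](Br)CC[C@@](C)(O[Si](CC)(CC)CC)[C@@H]1C/C=C(/C)C(=O)OCC | intermediate
24 | (2Z)-4-[(1R,3R,6R)-3-bromo-2,2,6-trimethyl-6-(triethylsilyloxy)cyclohexyl]-2-methylbut-2-en-1-ol | CC1(C)[C@H](Br)CC[C@@](C)(O[Si](CC)(CC)CC)[C@@H]1C/C=C(/C)CO | intermediate
25 | [(2R,3S)-3-{[(1R,3R,6R)-3-bromo-2,2,6-trimethyl-6-(triethylsilyloxy)cyclohexyl]methyl}-2-methyloxiran-2-yl]methanol | CC1(C)[C@H](Br)CC[C@@](C)(O[Si](CC)(CC)CC)[C@@H]1C[C@@H]2O[C@]2(C)CO | intermediate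
26 | (2S,3S)-3-{[(1R,3R,6R)-3-bromo-2,2,6-trimethyl-6-(triethylsilyloxy)cyclohexyl]methyl}-2-methyloxirane-2-carbaldehyde | CC1(C)[C@H](Br)CC[C@@](C)(O[Si](CC)(CC)CC)[C@@H]1C[C@@H]2O[C@]2(C)C=O | intermediate
27 | dimethyl (1-diazo-2-oxopropyl)phosphonate | COP(=O)(OC)C(=[N+]=[N-])C(C)=O | starting material
28 | {[(1R,2R,4R)-4-bromo-2-{[(2S,3R)-3-ethynyl-3-methyloxiran-2-yl]methyl}-1,3,3-trimethylcyclohexyl]oxy}triethylsilane | CC1(C)[C@H](Br)CC[C@@](C)(O[Si](CC)(CC)CC)[C@@H]1C[C@@H]2O[C@]2(C)C#C | intermediate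
29 | (1R,2R,4R)-4-bromo-2-{[(2S,3R)-3-ethynyl-3-methyloxiran-2-yl]methyl}-1,3,3-trimethylcyclohexan-1-ol | CC1(C)[C@H](Br)CC[C@@](C)(O)[C@@H]1C[C@@H]2O[C@]2(C)C#C | intermediate
30 | CNP0375295.2 (2R,5R,8S,9S,11R; 7E in the numbering used here) | CC1(C)[C@H](Br)CC[C@@]2(C)O/C(=C/Br)[C@@]3(C)O[C@H]3C[C@H]12 | target

Total step count: 21. Longest linear sequence: 21 steps (fully linear from 1).

Steps most likely to fail

1. Step 21.
- What may go wrong: the tertiary hydroxyl may be too slow for the 7-exo-dig attack. Bromination of the acetylenic C–H, plain dibromination of the triple bond, or 5-exo opening of the oxirane at C9 by O6 could then take over.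
- Fallback: it closes ring B by acylation instead of alkyne activation, sets out from 26 and comes back at 30.
- Course: Pinnick oxidation (NaClO2, NaH2PO4, 2-methylbut-2-ene) should give the silyl-protected epoxy acid F1. Buffered Bu4NF should then give the hydroxy epoxy acid F2. Yamaguchi lactonisation (2,4,6-trichlorobenzoyl chloride, Et3N, then DMAP, toluene, high dilution) should give the epoxy ε-lactone F3. Ramirez-type dibromomethylenation of the lactone carbonyl (CBr4, PPh3, toluene, reflux) would give the dibromomethylene enol ether F4.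
- Return to the route: hydrogenolysis of F4 with Bu3SnH and Pd(PPh3)4 follows. Zerovalent palladium inserts into the less hindered C–Br bond, the one cis to O6 and remote from quaternary C8. The bromine cis to C8 stays, which is 30.

2. Step 9.
- What may go wrong: hydrogen-atom transfer to the hindered bromoalkene may be slow, bromine may be lost by over-reduction, or the second hydrogen may be delivered with poor facial selectivity.
- Fallback: it installs bromine by substitution with inversion, sets out from 10 and comes back at 13.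
- Course: silylation (TBSCl, imidazole) should give the silyloxy ketone F5. LiB(s-Bu)3H attacks the C2 ketone from the equatorial side and should give the axial alcohol F6. An Appel reaction (CBr4, PPh3, toluene, heat) should invert C2 to the equatorial bromide F7, and Bu4NF removes the silyl group to give 13.

3. Step 13.
- What may go wrong: reduction of the C2–Br bond may compete, or opening at the hindered, neopentyl-type epoxide CH2 may be sluggish.
- Fallback: it avoids hydride altogether, sets out from 16 (skipping 17) and comes back at 18.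
- Course: Mukaiyama hydration (Mn(dpm)3, PhSiH3, O2, i-PrOH) generates the tertiary C5 radical. This radical is trapped by O2 on the equatorial face away from the axial C1 methyl and gives the tertiary hydroperoxide F8. PPh3 reduces F8 to 18.

Further compounds
F1 | step 21 | (2S,3S)-3-{[(1R,3R,6R)-3-bromo-2,2,6-trimethyl-6-(triethylsilyloxy)cyclohexyl]methyl}-2-methyloxirane-2-carboxylic acid | CC1(C)[C@H](Br)CC[C@@](C)(O[Si](CC)(CC)CC)[C@@H]1C[C@@H]2O[C@]2(C)C(=O)O
F2 | step 21 | (2S,3S)-3-{[(1R,3R,6R)-3-bromo-6-hydroxy-2,2,6-trimethylcyclohexyl]methyl}-2-methyloxirane-2-carboxylic acid | CC1(C)[C@H](Br)CC[C@@](C)(O)[C@@H]1C[C@@H]2O[C@]2(C)C(=O)O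
F3 | step 21 | epoxy ε-lactone, the analogue of 30 with C7=O in place of C7=C12HBr | CC1(C)[C@H](Br)CC[C@@]2(C)OC(=O)[C@@]3(C)O[C@H]3C[C@H]12
F4 | step 21 | dibromomethylene enol ether, the analogue of 30 with C7=CBr2 | CC1(C)[C@H](Br)CC[C@@]2(C)OC(=C(Br)Br)[C@@]3(C)O[C@H]3C[C@H]12
F5 | step 9 | (3R,4R)-4-(tert-butyldimethylsilyloxy)-3-(2,2-dimethoxyethyl)-2,2-dimethylcyclohexan-1-one | CC1(C)C(=O)CC[C@@H](O[Si](C)(C)C(C)(C)C)[C@@H]1CC(OC)OC
F6 | step 9 | (1S,3R,4R)-4-(tert-butyldimethylsilyloxy)-3-(2,2-dimethoxyethyl)-2,2-dimethylcyclohexan-1-ol | CC1(C)[C@@H](O)CC[C@@H](O[Si](C)(C)C(C)(C)C)[C@@H]1CC(OC)OC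
F7 | step 9 | {[(1R,2R,4R)-4-bromo-2-(2,2-dimethoxyethyl)-3,3-dimethylcyclohexyl]oxy}(tert-butyl)dimethylsilane | CC1(C)[C@H](Br)CC[C@@H](O[Si](C)(C)C(C)(C)C)[C@@H]1CC(OC)OC
F8 | step 13 | (1R,2R,4R)-4-bromo-2-(2,2-dimethoxyethyl)-1,3,3-trimethylcyclohexyl hydroperoxide | CC1(C)[C@H](Br)CC[C@@](C)(OO)[C@@H]1CC(OC)OC
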